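The route rests on disconnecting ring B at C5–C10 and C6–C7 (labdane numbering). The tetrasubstituted C8=C9 alkene, flanked by C7 and the quaternary C10, is the cyclohexene retron of a [4+2] addition between a diene C7=C8–C9=C10 and a C5=C6 dienophile joined through C1–C4. One thermal intramolecular Diels–Alder reaction of an (E)-vinyl sulfone closes rings A and B together and sets C5 and C10 (C6 only temporarily) under control of the pre-formed C4 quaternary centre. The precursor is an acyclic (4S) triene: methyl ester and sulfonylvinyl group on C4, a 2,3-disubstituted diene with the C20 methyl inside, and the C11–C15 chain as a TBDPS ether. The diene is completed before the ester/sulfone fragment is attached.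

Key step: step 14

Remark: tert-butyl(but-3-yn-1-yloxy)dimethylsilane is taken as a commercial starting material (otherwise one silylation of but-3-yn-1-ol precedes step 1).
Remark: the antipode of the chiral zinc catalyst in step 10 is assumed to be chosen so that diester 15 gives the (S)-hydroxy ester 17.

Step 1
Reactants: 1 tert-butyl(but-3-yn-1-yloxy)dimethylsilane
Product: 4 (2E)-5-[(tert-butyldimethylsilyl)oxy]-3-methylpent-2-en-1-ol, via alkenyldimethylalane 2 (not isolated), via lithium alkenylalanate 3 (not isolated)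
Conditions: Me3Al, Cp2ZrCl2 (cat.), CH2Cl2, 0 °C to rt; then n-BuLi, THF, −78 °C; (CH2O)n, −78 °C to rt; aq. Rochelle salt
Reagents that add atoms: trimethylaluminium C[Al](C)C; formaldehyde (from paraformaldehyde) C=O
Why: Zirconium-catalysed syn-methylalumination (Negishi carboalumination) puts CH3 on the internal and Al on the terminal alkyne carbon, and the derived alanate is hydroxymethylated with retention, which fixes the 13E trisubstituted alkene.

Step 2
Reactants: 4 (2E)-5-[(tert-butyldimethylsilyl)oxy]-3-methylpent-2-en-1-ol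
Product: 5 (2E)-1-[(tert-butyldiphenylsilyl)oxy]-5-[(tert-butyldimethylsilyl)oxy]-3-methylpent-2-ene
Conditions: TBDPSCl, imidazole, CH2Cl2, rt
Reagents that add atoms: tert-butyl(chloro)diphenylsilane CC(C)(C)[Si](Cl)(c1ccccc1)c1ccccc1
Why: Routine silylation of the primary allylic alcohol installs at O15 a silyl ether that is more robust than TBS and should survive the organometallic, thermal and reductive steps ahead.

Step 3
Reactants: 5 (2E)-1-[(tert-butyldiphenylsilyl)oxy]-5-[(tert-butyldimethylsilyl)oxy]-3-methylpent-2-ene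
Product: 6 (3E)-5-[(tert-butyldiphenylsilyl)oxy]-3-methylpent-3-en-1-ol
Conditions: PPTS (cat.), MeOH, rt
Reagents that add atoms: none
Why: Acid-catalysed methanolysis cleaves a primary TBS ether much faster than a primary TBDPS ether, a standard orthogonal pair.

Step 4
Reactants: 6 (3E)-5-[(tert-butyldiphenylsilyl)oxy]-3-methylpent-3-en-1-ol
Product: 7 tert-butyl{[(2E)-5-iodo-3-methylpent-2-en-1-yl]oxy}diphenylsilane
Conditions: I2, PPh3, imidazole, CH2Cl2, 0 °C
Reagents that add atoms: iodine II
Why: Appel-type iodination proceeds by SN2 displacement of an alkoxyphosphonium ion at the primary carbon and leaves the silyl ether and the alkene untouched.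

Step 5
Reactants: 7 tert-butyl{[(2E)-5-iodo-3-methylpent-2-en-1-yl]oxy}diphenylsilane; 8 methyl acetoacetate
Product: 9 methyl (5E)-2-acetyl-7-[(tert-butyldiphenylsilyl)oxy]-5-methylhept-5-enoate (racemic at C-2)
Conditions: K2CO3, acetone, reflux (8 in excess)
Reagents that add atoms: none
Why: Acetoacetic ester C-alkylation of the stabilised enolate by a primary iodide joins C9 to C11, and the racemic centre formed is erased in the next step.

Step 6
Reactants: 9 methyl (5E)-2-acetyl-7-[(tert-butyldiphenylsilyl)oxy]-5-methylhept-5-enoate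
Product: 10 methyl (2E,5E)-7-[(tert-butyldiphenylsilyl)oxy]-5-methyl-2-{1-[(trifluoromethanesulfonyl)oxy]ethylidene}hept-5-enoate (OTf cis to the C11 chain, CH3 cis to CO2Me)
Conditions: Tf2O, DBU, CH2Cl2, −78 °C
Reagents that add atoms: trifluoromethanesulfonic anhydride O=S(=O)(OS(=O)(=O)C(F)(F)F)C(F)(F)F
Why: O-sulfonylation of the non-chelated amidinium enolate, which prefers the enolate oxygen anti to the ester carbonyl, should give the (E)-enol triflate, the geometry that places C1 cis to C11 after a stereoretentive coupling.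

Step 7
Reactants: 10 methyl (2E,5E)-7-[(tert-butyldiphenylsilyl)oxy]-5-methyl-2-{1-[(trifluoromethanesulfonyl)oxy]ethylidene}hept-5-enoate
Product: 11 (2E,6E)-8-[(tert-butyldiphenylsilyl)oxy]-3-(2-hydroxypropan-2-yl)-6-methylocta-2,6-dien-2-yl trifluoromethanesulfonate
Conditions: MeMgBr, CeCl3, THF, −78 to 0 °C
Reagents that add atoms: methylmagnesium bromide C[Mg]Br
Why: Double 1,2-addition of the oxophilic, weakly basic methylcerium reagent converts the hindered ester into the dimethylcarbinol, while the enol triflate, held trans to the new alkoxide by the E geometry, should not be attacked at low temperature.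

Step 8
Reactants: 11 (2E,6E)-8-[(tert-butyldiphenylsilyl)oxy]-3-(2-hydroxypropan-2-yl)-6-methylocta-2,6-dien-2-yl trifluoromethanesulfonate
Product: 12 (2E,6E)-8-[(tert-butyldiphenylsilyl)oxy]-6-methyl-3-(prop-1-en-2-yl)octa-2,6-dien-2-yl trifluoromethanesulfonate
Conditions: Burgess reagent, toluene, 50 °C
Reagents that add atoms: none
Why: Burgess dehydration (syn-elimination through the sulfamate ester) can only remove a methyl hydrogen because C9 is sp2, so the isopropenyl end of the diene forms regiospecifically, and ionisation is disfavoured by the electron-poor triflyloxy alkene.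

Step 9
Reactants: 13 dimethyl methylmalonate; 14 allyl bromide
Product: 15 dimethyl 2-allyl-2-methylmalonate
Conditions: K2CO3, DMF, rt
Reagents that add atoms: none
Why: Malonate alkylation by a reactive allylic bromide builds the prochiral quaternary carbon that becomes C4 and brings in C1–C3 as an allyl group.

Step 10
Reactants: 15 dimethyl 2-allyl-2-methylmalonate
Product: 17 methyl (2S)-2-(hydroxymethyl)-2-methylpent-4-enoate, via silyl ether 16 (not isolated)
Conditions: Et2Zn (cat.), chiral tetradentate aminophenol ligand (cat.), (EtO)2MeSiH, THF, 0 °C to rt; then K2CO3, MeOH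
Reagents that add atoms: none
Why: Catalytic reductive desymmetrisation (hydrosilylation of one enantiotopic ester of an α,α-dialkyl malonate by a chiral dinuclear zinc hydride) sets the C4 quaternary stereocentre by catalyst control, and the mono-reduced product is protected from further reduction as its silyl ether.

Step 11
Reactants: 17 methyl (2S)-2-(hydroxymethyl)-2-methylpent-4-enoate
Product: 18 methyl (2S)-2-formyl-2-methylpent-4-enoate
Conditions: Dess–Martin periodinane, NaHCO3, CH2Cl2, rt
Reagents that add atoms: none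
Why: Dess–Martin oxidation of the neopentyl primary alcohol gives an aldehyde that cannot enolise, so the C4 configuration is secure.

Step 12
Reactants: 18 methyl (2S)-2-formyl-2-methylpent-4-enoate; 19 diethyl (phenylsulfonylmethyl)phosphonate
Product: 20 methyl (2S)-2-methyl-2-[(E)-2-(phenylsulfonyl)ethenyl]pent-4-enoate
Conditions: LiCl, DBU, MeCN, rt
Reagents that add atoms: none
Why: Horner–Wadsworth–Emmons olefination with the sulfonyl-stabilised phosphonate under mild Masamune–Roush conditions should give the (E)-vinyl sulfone and avoids nucleophilic deformylation of the hindered aldehyde.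

Step 13
Reactants: 20 methyl (2S)-2-methyl-2-[(E)-2-(phenylsulfonyl)ethenyl]pent-4-enoate; 12 (2E,6E)-8-[(tert-butyldiphenylsilyl)oxy]-6-methyl-3-(prop-1-en-2-yl)octa-2,6-dien-2-yl trifluoromethanesulfonate
Product: 22 methyl (2S,6E,10E)-12-[(tert-butyldiphenylsilyl)oxy]-2,6,10-trimethyl-2-[(E)-2-(phenylsulfonyl)ethenyl]-7-(prop-1-en-2-yl)dodeca-6,10-dienoate, via alkylborane 21 (not isolated)
Conditions: 9-BBN, THF, 0 °C to rt; then aq. K3PO4, 12, PdCl2(dppf) (cat.), AsPh3 (cat.), DMF, rt
Reagents that add atoms: none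
Why: Anti-Markovnikov hydroboration of the terminal alkene by 9-BBN (the electron-poor vinyl sulfone is inert) followed by B-alkyl Suzuki–Miyaura coupling with the dienyl triflate forms the C1–C10 bond with retention of the C9=C10 geometry.

Step 14
Reactants: 22 methyl (2S,6E,10E)-12-[(tert-butyldiphenylsilyl)oxy]-2,6,10-trimethyl-2-[(E)-2-(phenylsulfonyl)ethenyl]-7-(prop-1-en-2-yl)dodeca-6,10-dienoate
Product: 23 methyl (4S,5R,6S,10S)-15-[(tert-butyldiphenylsilyl)oxy]-6-(phenylsulfonyl)labda-8,13E-dien-19-oate (trans-decalin; H5 α, C20 methyl β, C19 ester β and axial, sulfone 6α and equatorial)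
Conditions: toluene (0.01 M, degassed), BHT (cat.), sealed tube, 180 °C
Reagents that add atoms: none
Why: A concerted, asynchronous, suprafacial [4+2] cycloaddition joins the diene C7=C8–C9=C10 to the sulfonyl-activated C5=C6 alkene, the closest known type being the thermal type-1 intramolecular Diels–Alder reaction of 1,7,9-decatrienes that carry a terminal sulfone and a (Z)-methyl on the tethered diene terminus. Ring B is closed as the new cyclohexene by the σ-bonds C5–C10 and C6–C7, and ring A is closed at the same time in the fused mode, the C1–C4 tether and the C5–C10 bond completing a six-membered chair. The trans ring fusion (H5 α, C20 β) follows from the tether-exo, sulfone-endo transition state together with the E geometry at C9=C10 that holds C1 outside and the methyl inside, and the 6α-sulfone (trans to C4) follows from suprafacial addition to the E-dienophile. The absolute sense is relayed from C4, because in the chair tether the flat ester takes the axial site syn to the C10 methyl while the C4 methyl stays equatorial, which avoids a methyl–methyl 1,3-diaxial contact and places C19 on the β face. The step needs endo over exo selectivity, π-facial selectivity and cycloaddition in preference to the reversible [1,5]-hydrogen shift of the inside methyl; the fully substituted C4 clashes with the C9 side chain in the tether-endo array, gem-disubstitution at C4 assists closure, and the quaternary C4 blocks vinyl-to-allyl sulfone isomerisation.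

Step 15
Reactants: 23 methyl (4S,5R,6S,10S)-15-[(tert-butyldiphenylsilyl)oxy]-6-(phenylsulfonyl)labda-8,13E-dien-19-oate
Product: 24 methyl (4S,5R,10S)-15-[(tert-butyldiphenylsilyl)oxy]labda-8,13E-dien-19-oate
Conditions: 6% Na(Hg), Na2HPO4, MeOH–THF, −20 °C to rt
Reagents that add atoms: none
Why: Reductive desulfonylation by electron transfer cleaves the C6–S bond of the secondary alkyl phenyl sulfone and the carbanion is protonated, which removes the temporary C6 stereocentre without touching the isolated alkenes or the hindered ester.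

Step 16
Reactants: 24 methyl (4S,5R,10S)-15-[(tert-butyldiphenylsilyl)oxy]labda-8,13E-dien-19-oate
Product: 25 (4S,5R,10S)-15-[(tert-butyldiphenylsilyl)oxy]labda-8,13E-dien-19-oic acid
Conditions: NaSEt, DMF, 90 °C; then aq. HCl to pH 3–4
Reagents that add atoms: none
Why: The axial, neopentyl-type C19 methyl ester resists saponification but is cleaved by SN2 attack of thiolate on the ester methyl group (nucleophilic dealkylation), which leaves the silyl ether, the alkenes and all stereocentres intact.

Step 17
Reactants: 25 (4S,5R,10S)-15-[(tert-butyldiphenylsilyl)oxy]labda-8,13E-dien-19-oic acid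
Product: 26 (4S,5R,10S)-15-hydroxylabda-8,13E-dien-19-oic acid
Conditions: TBAF, THF, rt
Reagents that add atoms: none
Why: Fluoride-mediated desilylation frees the primary allylic alcohol under conditions that do not affect the carboxylate or the alkenes.

Step 18
Reactants: 26 (4S,5R,10S)-15-hydroxylabda-8,13E-dien-19-oic acid
Product: 27 (4S,5R,10S)-15-acetoxylabda-8,13E-dien-19-oic acid (target)
Conditions: Ac2O, pyridine, 0 °C to rt; aq. work-up
Reagents that add atoms: acetic anhydride CC(=O)OC(C)=O
Why: Acetylation of the unhindered primary allylic alcohol is fast, whereas the hindered tertiary carboxylic acid should be recovered unchanged after aqueous work-up.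

Compound list
1 | tert-butyl(but-3-yn-1-yloxy)dimethylsilane | C#CCCO[Si](C)(C)C(C)(C)C | starting material
2 | [(1E)-4-[(tert-butyldimethylsilyl)oxy]-2-methylbut-1-en-1-yl]dimethylalane | CC(C)(C)[Si](C)(C)OCC/C(C)=C/[Al](C)C | intermediate (not isolated)
3 | lithium butyl[(1E)-4-[(tert-butyldimethylsilyl)oxy]-2-methylbut-1-en-1-yl]dimethylaluminate | CC(C)(C)[Si](C)(C)OCC/C(C)=C/[Al-](C)(C)CCCC.[Li+] | intermediate (not isolated)
4 | (2E)-5-[(tert-butyldimethylsilyl)oxy]-3-methylpent-2-en-1-ol | CC(C)(C)[Si](C)(C)OCC/C(C)=C/CO | intermediate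
5 | (2E)-1-[(tert-butyldiphenylsilyl)oxy]-5-[(tert-butyldimethylsilyl)oxy]-3-methylpent-2-ene | CC(C)(C)[Si](C)(C)OCC/C(C)=C/CO[Si](c1ccccc1)(c1ccccc1)C(C)(C)C | intermediate
6 | (3E)-5-[(tert-butyldiphenylsilyl)oxy]-3-methylpent-3-en-1-ol | OCC/C(C)=C/CO[Si](c1ccccc1)(c1ccccc1)C(C)(C)C | intermediate
7 | tert-butyl{[(2E)-5-iodo-3-methylpent-2-en-1-yl]oxy}diphenylsilane | ICC/C(C)=C/CO[Si](c1ccccc1)(c1ccccc1)C(C)(C)C | intermediate
8 | methyl acetoacetate | CC(=O)CC(=O)OC | starting material
9 | methyl (5E)-2-acetyl-7-[(tert-butyldiphenylsilyl)oxy]-5-methylhept-5-enoate (racemic) | CC(=O)C(CC/C(C)=C/CO[Si](c1ccccc1)(c1ccccc1)C(C)(C)C)C(=O)OC | intermediate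
10 | methyl (2E,5E)-7-[(tert-butyldiphenylsilyl)oxy]-5-methyl-2-{1-[(trifluoromethanesulfonyl)oxy]ethylidene}hept-5-enoate | C/C(OS(=O)(=O)C(F)(F)F)=C(/CC/C(C)=C/CO[Si](c1ccccc1)(c1ccccc1)C(C)(C)C)C(=O)OC | intermediate
11 | (2E,6E)-8-[(tert-butyldiphenylsilyl)oxy]-3-(2-hydroxypropan-2-yl)-6-methylocta-2,6-dien-2-yl trifluoromethanesulfonate | C/C(OS(=O)(=O)C(F)(F)F)=C(/CC/C(C)=C/CO[Si](c1ccccc1)(c1ccccc1)C(C)(C)C)C(C)(C)O | intermediate
12 | (2E,6E)-8-[(tert-butyldiphenylsilyl)oxy]-6-methyl-3-(prop-1-en-2-yl)octa-2,6-dien-2-yl trifluoromethanesulfonate | C=C(C)/C(CC/C(C)=C/CO[Si](c1ccccc1)(c1ccccc1)C(C)(C)C)=C(\C)OS(=O)(=O)C(F)(F)F | intermediate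
13 | dimethyl methylmalonate | COC(=O)C(C)C(=O)OC | starting material
14 | allyl bromide | C=CCBr | starting material
15 | dimethyl 2-allyl-2-methylmalonate | C=CCC(C)(C(=O)OC)C(=O)OC | intermediate
16 | methyl (2S)-2-{[(diethoxymethylsilyl)oxy]methyl}-2-methylpent-4-enoate | C=CC[C@](C)(C(=O)OC)CO[Si](C)(OCC)OCC | intermediate (not isolated)
17 | methyl (2S)-2-(hydroxymethyl)-2-methylpent-4-enoate | C=CC[C@](C)(C(=O)OC)CO | intermediate
18 | methyl (2S)-2-formyl-2-methylpent-4-enoate | C=CC[C@](C)(C(=O)OC)C=O | intermediate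
19 | diethyl (phenylsulfonylmethyl)phosphonate | CCOP(=O)(CS(=O)(=O)c1ccccc1)OCC | starting material
20 | methyl (2S)-2-methyl-2-[(E)-2-(phenylsulfonyl)ethenyl]pent-4-enoate | C=CC[C@](C)(C(=O)OC)/C=C/S(=O)(=O)c1ccccc1 | intermediate
21 | methyl (2S)-5-(9-borabicyclo[3.3.1]nonan-9-yl)-2-methyl-2-[(E)-2-(phenylsulfonyl)ethenyl]pentanoate | C1CCC2CCCC1B2CCC[C@](C)(C(=O)OC)/C=C/S(=O)(=O)c1ccccc1 | intermediate (not isolated)
22 | methyl (2S,6E,10E)-12-[(tert-butyldiphenylsilyl)oxy]-2,6,10-trimethyl-2-[(E)-2-(phenylsulfonyl)ethenyl]-7-(prop-1-en-2-yl)dodeca-6,10-dienoate | C=C(C)/C(CC/C(C)=C/CO[Si](c1ccccc1)(c1ccccc1)C(C)(C)C)=C(\C)CCC[C@](C)(C(=O)OC)/C=C/S(=O)(=O)c1ccccc1 | intermediate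
23 | methyl (4S,5R,6S,10S)-15-[(tert-butyldiphenylsilyl)oxy]-6-(phenylsulfonyl)labda-8,13E-dien-19-oate | CC(C)(C)[Si](c1ccccc1)(c1ccccc1)OC/C=C(\C)CCC1=C(C)C[C@H](S(=O)(=O)c3ccccc3)[C@H]2[C@@](C)(C(=O)OC)CCC[C@]12C | intermediate
24 | methyl (4S,5R,10S)-15-[(tert-butyldiphenylsilyl)oxy]labda-8,13E-dien-19-oate | CC(C)(C)[Si](c1ccccc1)(c1ccccc1)OC/C=C(\C)CCC1=C(C)CC[C@H]2[C@@](C)(C(=O)OC)CCC[C@]12C | intermediate
25 | (4S,5R,10S)-15-[(tert-butyldiphenylsilyl)oxy]labda-8,13E-dien-19-oic acid | CC(C)(C)[Si](c1ccccc1)(c1ccccc1)OC/C=C(\C)CCC1=C(C)CC[C@H]2[C@@](C)(C(=O)O)CCC[C@]12C | intermediate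
26 | (4S,5R,10S)-15-hydroxylabda-8,13E-dien-19-oic acid | OC/C=C(\C)CCC1=C(C)CC[C@H]2[C@@](C)(C(=O)O)CCC[C@]12C | intermediate
27 | (4S,5R,10S)-15-acetoxylabda-8,13E-dien-19-oic acid | CC(=O)OC/C=C(\C)CCC1=C(C)CC[C@H]2[C@@](C)(C(=O)O)CCC[C@]12C | target

Total step count: 18. Longest linear sequence: 14 steps (steps 1–8, then 13–18); the C4 fragment (steps 9–12) joins at step 13.

Steps most likely to fail

Step 14. Bond formation at the congested C5–C10 junction may be slow enough that the reversible [1,5]-hydrogen shift of the inside methyl, or intermolecular reaction, consumes the triene; endo/exo or π-facial discrimination may also be poor. The fallback keeps the disconnection but changes the dienophile design and sets out from aldehyde 18. Horner–Wadsworth–Emmons olefination with diethyl ({[3,5-bis(trifluoromethyl)phenyl]sulfonyl}methyl)phosphonate should give methyl (2S)-2-{(E)-2-[3,5-bis(trifluoromethyl)phenylsulfonyl]ethenyl}-2-methylpent-4-enoate F1. Hydroboration with 9-BBN gives the corresponding B-alkyl-9-borabicyclononane F2 (not isolated), which is coupled with triflate 12 as in step 13 to the aryl-sulfonyl triene F3. Its lower LUMO should allow cyclisation at a lower temperature, where the hydrogen shift is slower, to the 6α-arylsulfonyl cycloadduct F4. Na(Hg) desulfonylation of F4 returns to the route at 24.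

Step 7. The methyl nucleophile may attack the enol triflate (S–O cleavage or addition–elimination at C10) instead of the ester. The fallback sets out from keto ester 9 and uses the less electrophilic tosylate throughout. Enol tosylation under non-chelating conditions (TsCl, N-methylimidazole, Et3N), which is E-selective for α-substituted acetoacetates, should give methyl (2E,5E)-7-[(tert-butyldiphenylsilyl)oxy]-5-methyl-2-{1-[(4-methylbenzenesulfonyl)oxy]ethylidene}hept-5-enoate F5. Methylcerium addition then gives the tosyloxy dimethylcarbinol F6, and Burgess dehydration gives the dienyl tosylate F7. B-alkyl Suzuki–Miyaura coupling of F7 with borane 21 under a bulky biarylphosphine catalyst (Pd(OAc)2, XPhos, K3PO4), as needed for alkenyl tosylates, returns to the route at 22.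

Step 10. Discrimination between the two enantiotopic ester groups (methyl against allyl on the prochiral carbon) may be insufficient, giving low enantiomeric purity at C4. The fallback sets out from diester 15 and replaces catalyst control by enzymatic hydrolysis. Pig liver esterase (pH 7.5 buffer, DMSO cosolvent) is assumed to give the half-ester (2S)-2-(methoxycarbonyl)-2-methylpent-4-enoic acid F8, whose acid handle allows enantiomeric enrichment at this stage. Activation with isobutyl chloroformate and N-methylmorpholine gives the isobutyl carbonic mixed anhydride of this acid F9, and NaBH4 reduction of the activated carboxyl (the methyl ester is retained) returns to the route at 17.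

Further compounds
F1 | step 14 | methyl (2S)-2-{(E)-2-[3,5-bis(trifluoromethyl)phenylsulfonyl]ethenyl}-2-methylpent-4-enoate | C=CC[C@](C)(C(=O)OC)/C=C/S(=O)(=O)c1cc(C(F)(F)F)cc(C(F)(F)F)c1
F2 | step 14 | methyl (2S)-5-(9-borabicyclo[3.3.1]nonan-9-yl)-2-{(E)-2-[3,5-bis(trifluoromethyl)phenylsulfonyl]ethenyl}-2-methylpentanoate | C1CCC2CCCC1B2CCC[C@](C)(C(=O)OC)/C=C/S(=O)(=O)c1cc(C(F)(F)F)cc(C(F)(F)F)c1
F3 | step 14 | methyl (2S,6E,10E)-2-{(E)-2-[3,5-bis(trifluoromethyl)phenylsulfonyl]ethenyl}-12-[(tert-butyldiphenylsilyl)oxy]-2,6,10-trimethyl-7-(prop-1-en-2-yl)dodeca-6,10-dienoate | C=C(C)/C(CC/C(C)=C/CO[Si](c1ccccc1)(c1ccccc1)C(C)(C)C)=C(\C)CCC[C@](C)(C(=O)OC)/C=C/S(=O)(=O)c1cc(C(F)(F)F)cc(C(F)(F)F)c1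
F4 | step 14 | methyl (4S,5R,6S,10S)-6-[3,5-bis(trifluoromethyl)phenylsulfonyl]-15-[(tert-butyldiphenylsilyl)oxy]labda-8,13E-dien-19-oate | CC(C)(C)[Si](c1ccccc1)(c1ccccc1)OC/C=C(\C)CCC1=C(C)C[C@H](S(=O)(=O)c3cc(C(F)(F)F)cc(C(F)(F)F)c3)[C@H]2[C@@](C)(C(=O)OC)CCC[C@]12C
F5 | step 7 | methyl (2E,5E)-7-[(tert-butyldiphenylsilyl)oxy]-5-methyl-2-{1-[(4-methylbenzenesulfonyl)oxy]ethylidene}hept-5-enoate | C/C(OS(=O)(=O)c1ccc(C)cc1)=C(/CC/C(C)=C/CO[Si](c1ccccc1)(c1ccccc1)C(C)(C)C)C(=O)OC
F6 | step 7 | (2E,6E)-8-[(tert-butyldiphenylsilyl)oxy]-3-(2-hydroxypropan-2-yl)-6-methylocta-2,6-dien-2-yl 4-methylbenzenesulfonate | C/C(OS(=O)(=O)c1ccc(C)cc1)=C(/CC/C(C)=C/CO[Si](c1ccccc1)(c1ccccc1)C(C)(C)C)C(C)(C)O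
F7 | step 7 | (2E,6E)-8-[(tert-butyldiphenylsilyl)oxy]-6-methyl-3-(prop-1-en-2-yl)octa-2,6-dien-2-yl 4-methylbenzenesulfonate | C=C(C)/C(CC/C(C)=C/CO[Si](c1ccccc1)(c1ccccc1)C(C)(C)C)=C(\C)OS(=O)(=O)c1ccc(C)cc1
F8 | step 10 | (2S)-2-(methoxycarbonyl)-2-methylpent-4-enoic acid | C=CC[C@](C)(C(=O)OC)C(=O)O
F9 | step 10 | isobutyl carbonic mixed anhydride of (2S)-2-(methoxycarbonyl)-2-methylpent-4-enoic acid (configuration unchanged) | C=CC[C@](C)(C(=O)OC)C(=O)OC(=O)OCC(C)C
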